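**Plan**

- Locants: ring A is C1 (chain), C2 (O‑tigloyl), C3/C4 (oxirane, CH3 on C4), C5 (C=O), C6 (OAc); the chain is C7(=C14H2)–C8(O‑tigloyl)–C9–C10/C11 (oxirane); α is the face of the C1 chain, β the opposite face.
- Feature: the C5 ketone and C6 carbinol of ring A form an α‑ketol next to C1, so C6 can be the formyl carbon of a 1‑formylcyclopent‑2‑en‑1‑ol; after removal of the three esters and both oxiranes the C1–C6 bond is cut by a retro α‑ketol shift.
- The cyclopentenol is cut at C5–C6 (dithiane anion on a cyclopentenone), the cyclopentenone at C1–C2 (Piancatelli rearrangement; 3‑methylfuran‑2‑carbaldehyde brings C1–C5 and the C4 methyl) and at C1–C7 (alkenyllithium); the chain is cut at C7–C8 (acetylide plus 4‑methylpent‑3‑enal).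
- Forward: chain (steps 1–6), furylcarbinol (7), five‑membered ring (8), six‑membered ring A by one‑carbon ring expansion (12), then C6 acetate, ring oxirane, C2 tiglate, C8 tiglate, chain oxirane.
- Stereochemistry: C8 by asymmetric transfer hydrogenation; C1/C2 trans by conrotatory electrocyclisation, their absolute sense by separating the two trans isomers against C8; C6 in the ketol shift; C3/C4 by epoxidation anti to O‑2; C2 by Mitsunobu inversion; C10 by Shi epoxidation.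

Key step: step 12

Assumption: the two trans isomers formed in step 8 differ enough (three stereocentres, free hydroxyl) to be separated by chromatography.
Abbreviations: PMB = 4‑methoxybenzyl, TBS = tert‑butyldimethylsilyl, Tig = (E)‑2‑methylbut‑2‑enoyl.

**Route**

Step 1
Reactants: 1 4‑methylpent‑3‑en‑1‑ol
Product: 2 4‑methylpent‑3‑enal
Conditions: PhI(OAc)2, TEMPO (10 mol%), CH2Cl2, rt
Reagents that add atoms: none
Why: TEMPO/PhI(OAc)2 oxidation of a primary alcohol stops at the aldehyde in a base‑free medium, so the β,γ‑double bond should not move into conjugation; no stereocentre is formed and the volatile aldehyde is used as a solution.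

Step 2
Reactants: 2 4‑methylpent‑3‑enal; 3 ethynyltrimethylsilane
Product: 5 rac‑6‑methyl‑1‑(trimethylsilyl)hept‑5‑en‑1‑yn‑3‑ol, via lithium (trimethylsilyl)acetylide 4 (not isolated)
Conditions: 3, n‑BuLi, THF, −78 °C; then 2, −78 → −20 °C; H2O
Reagents that add atoms: none
Why: 1,2‑addition of a lithium acetylide to an aldehyde at low temperature outruns enolisation of the β,γ‑unsaturated aldehyde; the carbinol is left racemic because it is oxidised in step 3.

Step 3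
Reactants: 5 rac‑6‑methyl‑1‑(trimethylsilyl)hept‑5‑en‑1‑yn‑3‑ol
Product: 6 6‑methyl‑1‑(trimethylsilyl)hept‑5‑en‑1‑yn‑3‑one
Conditions: Dess–Martin periodinane, CH2Cl2, 0 °C → rt
Reagents that add atoms: none
Why: Dess–Martin oxidation of a propargylic alcohol to the ynone under non‑basic conditions that should leave the skipped double bond in place; the stereocentre is removed on purpose.

Step 4
Reactants: 6 6‑methyl‑1‑(trimethylsilyl)hept‑5‑en‑1‑yn‑3‑one
Product: 7 (3S)‑6‑methyl‑1‑(trimethylsilyl)hept‑5‑en‑1‑yn‑3‑ol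
Conditions: Ru[(S,S)‑TsDPEN](p‑cymene) (0.5 mol%; TsDPEN = N‑tosyl‑1,2‑diphenylethylenediamine), i‑PrOH, rt
Reagents that add atoms: none
Why: Noyori asymmetric transfer hydrogenation of an α,β‑acetylenic ketone: hydride and proton pass from Ru–H/N–H through a six‑membered transition state in which the alkynyl group takes the place usually held by an aryl group, so the (S,S) catalyst should give the (S)‑carbinol (C8), and the base‑free medium spares the β,γ‑alkene.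

Step 5
Reactants: 7 (3S)‑6‑methyl‑1‑(trimethylsilyl)hept‑5‑en‑1‑yn‑3‑ol
Product: 9 (3S)‑3‑(PMBO)‑6‑methylhept‑5‑en‑1‑yne, via terminal alkynol 8 (not isolated)
Conditions: K2CO3 (0.2 equiv), MeOH, rt; solvent switch; then NaH, PMBCl, Bu4NI (cat.), THF/DMF, 0 °C → rt
Reagents that add atoms: 4‑methoxybenzyl chloride, COc1ccc(CCl)cc1
Why: methoxide‑mediated protodesilylation of the alkynylsilane followed by Williamson etherification of the sodium alkoxide; telescoping avoids isolating the volatile alkynol, and C8 is not touched.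

Step 6
Reactants: 9 (3S)‑3‑(PMBO)‑6‑methylhept‑5‑en‑1‑yne
Product: 10 tributyl[(3S)‑3‑(PMBO)‑6‑methylhepta‑1,5‑dien‑2‑yl]stannane
Conditions: Bu3SnH, Mo(CO)3(CNt‑Bu)3 (2 mol%), hydroquinone (cat.), THF, 55 °C
Reagents that add atoms: tributyltin hydride, CCCC[SnH](CCCC)CCCC
Why: molybdenum‑catalysed hydrostannation of a terminal propargylic ether places tin on the internal carbon next to the oxygenated centre; hydroquinone suppresses the radical pathway to the terminal stannane, and no stereocentre is formed.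

Step 7
Reactants: 10 tributyl[(3S)‑3‑(PMBO)‑6‑methylhepta‑1,5‑dien‑2‑yl]stannane; 11 3‑methylfuran‑2‑carbaldehyde
Product: 13 (3S)‑3‑(PMBO)‑6‑methyl‑2‑methylidene‑1‑(3‑methylfuran‑2‑yl)hept‑5‑en‑1‑ol (both C1 epimers), via alkenyllithium 12 (not isolated)
Conditions: 10, n‑BuLi, THF, −78 °C; then 11, −78 °C; H2O
Reagents that add atoms: none
Why: tin–lithium exchange followed by 1,2‑addition of the alkenyllithium to the aldehyde forms C1–C7; the carbinol centre is left uncontrolled because it is ionised in step 8, and at −78 °C loss of the allylic PMB‑oxy group from the alkenyllithium should not compete.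

Step 8
Reactants: 13 (3S)‑3‑(PMBO)‑6‑methyl‑2‑methylidene‑1‑(3‑methylfuran‑2‑yl)hept‑5‑en‑1‑ol
Product: 14 (4S,5R)‑4‑hydroxy‑2‑methyl‑5‑[(3S)‑3‑(PMBO)‑6‑methylhepta‑1,5‑dien‑2‑yl]cyclopent‑2‑en‑1‑one
Conditions: Dy(OTf)3 (10 mol%), t‑BuOH/H2O (5:1), 80 °C
Reagents that add atoms: water, O
Why: Piancatelli rearrangement: ionisation to a 2‑alkylidenefuranium ion, addition of water at the furan C5 (the later C2), ring opening and conrotatory 4π electrocyclisation of the hydroxypentadienyl cation set C1 and C2 trans; the remote C8 centre is not expected to bias the sense of rotation, so the two trans isomers are separated by chromatography here and the (4S,5R) isomer is carried on.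

Step 9
Reactants: 14 (4S,5R)‑4‑hydroxy‑2‑methyl‑5‑[(3S)‑3‑(PMBO)‑6‑methylhepta‑1,5‑dien‑2‑yl]cyclopent‑2‑en‑1‑one
Product: 15 (4S,5R)‑4‑(TBSO)‑2‑methyl‑5‑[(3S)‑3‑(PMBO)‑6‑methylhepta‑1,5‑dien‑2‑yl]cyclopent‑2‑en‑1‑one
Conditions: TBSCl, imidazole, DMF, rt
Reagents that add atoms: tert‑butyl(chloro)dimethylsilane, CC(C)(C)[Si](C)(C)Cl
Why: imidazole‑promoted silylation of a secondary alcohol is mild enough to avoid β‑elimination of the β‑hydroxy ketone; no stereocentre changes.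

Step 10
Reactants: 15 (4S,5R)‑4‑(TBSO)‑2‑methyl‑5‑[(3S)‑3‑(PMBO)‑6‑methylhepta‑1,5‑dien‑2‑yl]cyclopent‑2‑en‑1‑one; 16 1,3‑dithiane
Product: 18 (1R,4S,5R)‑4‑(TBSO)‑1‑(1,3‑dithian‑2‑yl)‑2‑methyl‑5‑[(3S)‑3‑(PMBO)‑6‑methylhepta‑1,5‑dien‑2‑yl]cyclopent‑2‑en‑1‑ol, via 2‑lithio‑1,3‑dithiane 17 (not isolated)
Conditions: 16, n‑BuLi, THF, −30 °C; then 15, −78 °C; H2O
Reagents that add atoms: none
Why: Corey–Seebach 1,2‑addition of 2‑lithio‑1,3‑dithiane to the α‑methyl enone (1,2‑selective in THF without HMPA) from the β face, anti to the adjacent C1 substituent, places the C5 hydroxyl α; low temperature suppresses enolisation towards C1.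

Step 11
Reactants: 18 (1R,4S,5R)‑4‑(TBSO)‑1‑(1,3‑dithian‑2‑yl)‑2‑methyl‑5‑[(3S)‑3‑(PMBO)‑6‑methylhepta‑1,5‑dien‑2‑yl]cyclopent‑2‑en‑1‑ol
Product: 19 (1R,4S,5R)‑4‑(TBSO)‑1‑hydroxy‑2‑methyl‑5‑[(3S)‑3‑(PMBO)‑6‑methylhepta‑1,5‑dien‑2‑yl]cyclopent‑2‑ene‑1‑carbaldehyde
Conditions: PhI(OCOCF3)2, MeCN/H2O (9:1), 0 °C, short reaction time
Reagents that add atoms: water, O
Why: oxidative dithioacetal hydrolysis is fast at 0 °C, so the aldehyde should be unmasked before the silyl ether, the PMB ether, the alkenes or the tertiary allylic alcohol react and before the hydroxy aldehyde rearranges; no stereocentre is touched.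

Step 12
Reactants: 19 (1R,4S,5R)‑4‑(TBSO)‑1‑hydroxy‑2‑methyl‑5‑[(3S)‑3‑(PMBO)‑6‑methylhepta‑1,5‑dien‑2‑yl]cyclopent‑2‑ene‑1‑carbaldehyde
Product: 20 (4S,5S,6S)‑4‑(TBSO)‑6‑hydroxy‑2‑methyl‑5‑[(3S)‑3‑(PMBO)‑6‑methylhepta‑1,5‑dien‑2‑yl]cyclohex‑2‑en‑1‑one
Conditions: Et3N (3 equiv), MeOH, 0 → 40 °C
Reagents that add atoms: none
Why: α‑ketol (acyloin) rearrangement of a tertiary α‑hydroxy aldehyde: the amine‑generated C5 alkoxide pushes the C5–C1 ring bond onto the formyl carbon C6 in a concerted 1,2‑shift, so C1–C6 forms and C5 becomes the ketone; the closest known reaction type is the ring expansion of 1‑hydroxycycloalkanecarbaldehydes to 2‑hydroxycycloalkanones. Ring A therefore closes by ring enlargement of the cyclopentene (one‑carbon insertion by a suprafacial 1,2‑alkyl shift, not a cyclisation), and C1 migrates with retention. The new C6 centre is set in the shift: in the protic, non‑chelating medium the C5–O and C6=O dipoles are opposed, C1 then adds to the face of the aldehyde that places O‑6 β (trans to the chain), and this is also the more stable all‑equatorial arrangement should C6 equilibrate. The selectivity needed is migration of C1 and not of vinylic C4; it is secured by the C3=C4 double bond, which stays on C5 and conjugates with the developing carbonyl group, and by the secondary, allylic nature of C1. If C4 migrates in part, tautomerisation of that ketol into conjugation leads to the same enone constitution. The aldehyde‑to‑ketone change and the enone make the step irreversible in practice, and the weak base keeps enolisation of the product slow.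

Step 13
Reactants: 20 (4S,5S,6S)‑4‑(TBSO)‑6‑hydroxy‑2‑methyl‑5‑[(3S)‑3‑(PMBO)‑6‑methylhepta‑1,5‑dien‑2‑yl]cyclohex‑2‑en‑1‑one
Product: 21 (1S,5S,6S)‑5‑(TBSO)‑3‑methyl‑2‑oxo‑6‑[(3S)‑3‑(PMBO)‑6‑methylhepta‑1,5‑dien‑2‑yl]cyclohex‑3‑en‑1‑yl acetate
Conditions: Ac2O, pyridine, DMAP (cat.), CH2Cl2, 0 °C → rt
Reagents that add atoms: acetic anhydride, CC(=O)OC(C)=O
Why: DMAP‑catalysed acetylation of the only free hydroxyl (the secondary α‑hydroxy ketone) proceeds with retention at C6.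

Step 14
Reactants: 21 (1S,5S,6S)‑5‑(TBSO)‑3‑methyl‑2‑oxo‑6‑[(3S)‑3‑(PMBO)‑6‑methylhepta‑1,5‑dien‑2‑yl]cyclohex‑3‑en‑1‑yl acetate
Product: 22 (1S,3S,4S,5R,6S)‑5‑(TBSO)‑1‑methyl‑2‑oxo‑4‑[(3S)‑3‑(PMBO)‑6‑methylhepta‑1,5‑dien‑2‑yl]‑7‑oxabicyclo[4.1.0]heptan‑3‑yl acetate (3α,4α‑oxirane in ring A locants)
Conditions: t‑BuOOH, DBU, CH2Cl2, 0 °C
Reagents that add atoms: tert‑butyl hydroperoxide, CC(C)(C)OO
Why: Weitz–Scheffer nucleophilic epoxidation: the tert‑butylperoxide anion adds to C3 anti to the neighbouring C2 silyloxy group (as known for 4‑silyloxycyclohex‑2‑enones) and the enolate closes the oxirane on the same α face, which sets C3 and C4; the electron‑rich chain alkenes do not react with a nucleophilic oxidant.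

Step 15
Reactants: 22 epoxy ketone (2β‑OTBS)
Product: 23 (1S,3S,4R,5R,6S)‑5‑hydroxy‑1‑methyl‑2‑oxo‑4‑[(3S)‑3‑(PMBO)‑6‑methylhepta‑1,5‑dien‑2‑yl]‑7‑oxabicyclo[4.1.0]heptan‑3‑yl acetate
Conditions: HF·pyridine, pyridine, THF, 0 °C → rt
Reagents that add atoms: none
Why: fluoride cleavage of the secondary silyl ether under buffered, weakly acidic conditions is chosen over basic Bu4NF to avoid acetyl migration from O‑6, Payne rearrangement of the trans epoxy alcohol and epimerisation at C6.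

Step 16
Reactants: 23 epoxy alcohol (2β‑OH); 24 tiglic acid
Product: 25 (1S,3S,4R,5S,6S)‑3‑acetoxy‑1‑methyl‑2‑oxo‑4‑[(3S)‑3‑(PMBO)‑6‑methylhepta‑1,5‑dien‑2‑yl]‑7‑oxabicyclo[4.1.0]heptan‑5‑yl (2E)‑2‑methylbut‑2‑enoate
Conditions: PPh3, DIAD, toluene, 0 °C → rt
Reagents that add atoms: none
Why: Mitsunobu esterification: the tiglate anion displaces the oxyphosphonium group at C2 with inversion, turning the 2β alcohol into the 2α ester (cis to the chain and to the oxirane); O‑8 is still protected.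

Step 17
Reactants: 25 C2 tiglate PMB ether
Product: 26 (1S,3S,4R,5S,6S)‑3‑acetoxy‑4‑[(3S)‑3‑hydroxy‑6‑methylhepta‑1,5‑dien‑2‑yl]‑1‑methyl‑2‑oxo‑7‑oxabicyclo[4.1.0]heptan‑5‑yl (2E)‑2‑methylbut‑2‑enoate
Conditions: DDQ (1.2 equiv), CH2Cl2/pH 7 buffer (10:1), 0 °C
Reagents that add atoms: none
Why: oxidative cleavage of the PMB ether (electron transfer from the anisyl ring, then hemiacetal collapse) in buffered wet CH2Cl2 leaves esters, oxirane and alkenes untouched; C8 keeps its configuration.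

Step 18
Reactants: 26 C8 alcohol; 24 tiglic acid
Product: 28 (1S,3S,4R,5S,6S)‑3‑acetoxy‑1‑methyl‑4‑[(3S)‑6‑methyl‑3‑(TigO)hepta‑1,5‑dien‑2‑yl]‑2‑oxo‑7‑oxabicyclo[4.1.0]heptan‑5‑yl (2E)‑2‑methylbut‑2‑enoate, via mixed anhydride 27 (not isolated)
Conditions: 24, 2,4,6‑trichlorobenzoyl chloride, Et3N, toluene, rt; then 26, DMAP, rt → 40 °C
Reagents that add atoms: none
Why: Yamaguchi esterification through the mixed anhydride and the acylpyridinium ion acylates the hindered allylic C8 alcohol with retention and without isomerising the (E)‑enoate.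

Step 19
Reactants: 28 bis‑tiglate
Product: 29 CNP0407453.3
Conditions: D‑fructose‑derived Shi ketone (0.3 equiv), KHSO5 (as 2KHSO5·KHSO4·K2SO4), K2CO3, Bu4NHSO4 (cat.), MeCN/CH2(OMe)2/aq. Na2B4O7–Na2H2EDTA buffer, 0 °C
Reagents that add atoms: potassium peroxymonosulfate, [K+].[O-]S(=O)(=O)OO
Why: Shi asymmetric epoxidation: the chiral dioxirane transfers oxygen through a spiro transition state to the only electron‑rich trisubstituted alkene (C10=C11) and should give the (10R) oxirane, while the 1,1‑disubstituted alkene next to the C8 ester and the two enoates are too electron‑poor to compete.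

**Compound list**

1 | 4‑methylpent‑3‑en‑1‑ol | CC(C)=CCCO | starting material
2 | 4‑methylpent‑3‑enal | CC(C)=CCC=O | intermediate
3 | ethynyltrimethylsilane | C#C[Si](C)(C)C | starting material
4 | lithium (trimethylsilyl)acetylide | [Li]C#C[Si](C)(C)C | intermediate (not isolated)
5 | rac‑6‑methyl‑1‑(trimethylsilyl)hept‑5‑en‑1‑yn‑3‑ol | CC(C)=CCC(O)C#C[Si](C)(C)C | intermediate
6 | 6‑methyl‑1‑(trimethylsilyl)hept‑5‑en‑1‑yn‑3‑one | CC(C)=CCC(=O)C#C[Si](C)(C)C | intermediate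
7 | (3S)‑6‑methyl‑1‑(trimethylsilyl)hept‑5‑en‑1‑yn‑3‑ol | C[Si](C)(C)C#C[C@H](CC=C(C)C)O | intermediate
8 | (3S)‑6‑methylhept‑5‑en‑1‑yn‑3‑ol | C#C[C@H](CC=C(C)C)O | intermediate (not isolated)
9 | 1‑methoxy‑4‑({[(3S)‑6‑methylhept‑5‑en‑1‑yn‑3‑yl]oxy}methyl)benzene | C#C[C@H](CC=C(C)C)OCc1ccc(OC)cc1 | intermediate
10 | tributyl{(3S)‑3‑[(4‑methoxyphenyl)methoxy]‑6‑methylhepta‑1,5‑dien‑2‑yl}stannane | C=C([Sn](CCCC)(CCCC)CCCC)[C@H](CC=C(C)C)OCc1ccc(OC)cc1 | intermediate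
11 | 3‑methylfuran‑2‑carbaldehyde | Cc1ccoc1C=O | starting material
12 | {(3S)‑3‑[(4‑methoxyphenyl)methoxy]‑6‑methylhepta‑1,5‑dien‑2‑yl}lithium | [Li]C(=C)[C@H](CC=C(C)C)OCc1ccc(OC)cc1 | intermediate (not isolated)
13 | (3S)‑3‑[(4‑methoxyphenyl)methoxy]‑6‑methyl‑2‑methylidene‑1‑(3‑methylfuran‑2‑yl)hept‑5‑en‑1‑ol, both C1 epimers | C=C(C(O)c1occc1C)[C@H](CC=C(C)C)OCc1ccc(OC)cc1 | intermediate
14 | (4S,5R)‑4‑hydroxy‑5‑{(3S)‑3‑[(4‑methoxyphenyl)methoxy]‑6‑methylhepta‑1,5‑dien‑2‑yl}‑2‑methylcyclopent‑2‑en‑1‑one | C=C([C@@H]1[C@@H](O)C=C(C)C1=O)[C@H](CC=C(C)C)OCc1ccc(OC)cc1 | intermediate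
15 | (4S,5R)‑4‑{[tert‑butyl(dimethyl)silyl]oxy}‑5‑{(3S)‑3‑[(4‑methoxyphenyl)methoxy]‑6‑methylhepta‑1,5‑dien‑2‑yl}‑2‑methylcyclopent‑2‑en‑1‑one | C=C([C@@H]1[C@@H](O[Si](C)(C)C(C)(C)C)C=C(C)C1=O)[C@H](CC=C(C)C)OCc1ccc(OC)cc1 | intermediate
16 | 1,3‑dithiane | C1CSCSC1 | starting material
17 | 2‑lithio‑1,3‑dithiane | [Li]C1SCCCS1 | intermediate (not isolated)
18 | (1R,4S,5R)‑4‑{[tert‑butyl(dimethyl)silyl]oxy}‑1‑(1,3‑dithian‑2‑yl)‑5‑{(3S)‑3‑[(4‑methoxyphenyl)methoxy]‑6‑methylhepta‑1,5‑dien‑2‑yl}‑2‑methylcyclopent‑2‑en‑1‑ol | C=C([C@@H]1[C@@H](O[Si](C)(C)C(C)(C)C)C=C(C)[C@@]1(O)C2SCCCS2)[C@H](CC=C(C)C)OCc1ccc(OC)cc1 | intermediate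
19 | (1R,4S,5R)‑4‑{[tert‑butyl(dimethyl)silyl]oxy}‑1‑hydroxy‑5‑{(3S)‑3‑[(4‑methoxyphenyl)methoxy]‑6‑methylhepta‑1,5‑dien‑2‑yl}‑2‑methylcyclopent‑2‑ene‑1‑carbaldehyde (key‑step precursor) | C=C([C@@H]1[C@@H](O[Si](C)(C)C(C)(C)C)C=C(C)[C@@]1(O)C=O)[C@H](CC=C(C)C)OCc1ccc(OC)cc1 | intermediate
20 | (4S,5S,6S)‑4‑{[tert‑butyl(dimethyl)silyl]oxy}‑6‑hydroxy‑5‑{(3S)‑3‑[(4‑methoxyphenyl)methoxy]‑6‑methylhepta‑1,5‑dien‑2‑yl}‑2‑methylcyclohex‑2‑en‑1‑one (key‑step product) | C=C([C@@H]1[C@@H](O[Si](C)(C)C(C)(C)C)C=C(C)C(=O)[C@H]1O)[C@H](CC=C(C)C)OCc1ccc(OC)cc1 | intermediate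
21 | (1S,5S,6S)‑5‑{[tert‑butyl(dimethyl)silyl]oxy}‑6‑{(3S)‑3‑[(4‑methoxyphenyl)methoxy]‑6‑methylhepta‑1,5‑dien‑2‑yl}‑3‑methyl‑2‑oxocyclohex‑3‑en‑1‑yl acetate | C=C([C@@H]1[C@@H](O[Si](C)(C)C(C)(C)C)C=C(C)C(=O)[C@H]1OC(C)=O)[C@H](CC=C(C)C)OCc1ccc(OC)cc1 | intermediate
22 | (1S,3S,4S,5R,6S)‑5‑{[tert‑butyl(dimethyl)silyl]oxy}‑4‑{(3S)‑3‑[(4‑methoxyphenyl)methoxy]‑6‑methylhepta‑1,5‑dien‑2‑yl}‑1‑methyl‑2‑oxo‑7‑oxabicyclo[4.1.0]heptan‑3‑yl acetate | C=C([C@@H]1[C@@H](O[Si](C)(C)C(C)(C)C)[C@@H]2O[C@]2(C)C(=O)[C@H]1OC(C)=O)[C@H](CC=C(C)C)OCc1ccc(OC)cc1 | intermediate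
23 | (1S,3S,4R,5R,6S)‑5‑hydroxy‑4‑{(3S)‑3‑[(4‑methoxyphenyl)methoxy]‑6‑methylhepta‑1,5‑dien‑2‑yl}‑1‑methyl‑2‑oxo‑7‑oxabicyclo[4.1.0]heptan‑3‑yl acetate | C=C([C@@H]1[C@@H](O)[C@@H]2O[C@]2(C)C(=O)[C@H]1OC(C)=O)[C@H](CC=C(C)C)OCc1ccc(OC)cc1 | intermediate
24 | tiglic acid, (2E)‑2‑methylbut‑2‑enoic acid | C/C=C(\C)C(=O)O | starting material
25 | (1S,3S,4R,5S,6S)‑3‑acetoxy‑4‑{(3S)‑3‑[(4‑methoxyphenyl)methoxy]‑6‑methylhepta‑1,5‑dien‑2‑yl}‑1‑methyl‑2‑oxo‑7‑oxabicyclo[4.1.0]heptan‑5‑yl (2E)‑2‑methylbut‑2‑enoate | C=C([C@@H]1[C@H](OC(=O)/C(C)=C/C)[C@@H]2O[C@]2(C)C(=O)[C@H]1OC(C)=O)[C@H](CC=C(C)C)OCc1ccc(OC)cc1 | intermediate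
26 | (1S,3S,4R,5S,6S)‑3‑acetoxy‑4‑[(3S)‑3‑hydroxy‑6‑methylhepta‑1,5‑dien‑2‑yl]‑1‑methyl‑2‑oxo‑7‑oxabicyclo[4.1.0]heptan‑5‑yl (2E)‑2‑methylbut‑2‑enoate | C=C([C@@H]1[C@H](OC(=O)/C(C)=C/C)[C@@H]2O[C@]2(C)C(=O)[C@H]1OC(C)=O)[C@H](CC=C(C)C)O | intermediate
27 | (2E)‑2‑methylbut‑2‑enoic 2,4,6‑trichlorobenzoic anhydride | C/C=C(\C)C(=O)OC(=O)c1c(Cl)cc(Cl)cc1Cl | intermediate (not isolated)
28 | (1S,3S,4R,5S,6S)‑3‑acetoxy‑1‑methyl‑4‑[(3S)‑6‑methyl‑3‑{[(2E)‑2‑methylbut‑2‑enoyl]oxy}hepta‑1,5‑dien‑2‑yl]‑2‑oxo‑7‑oxabicyclo[4.1.0]heptan‑5‑yl (2E)‑2‑methylbut‑2‑enoate | C=C([C@@H]1[C@H](OC(=O)/C(C)=C/C)[C@@H]2O[C@]2(C)C(=O)[C@H]1OC(C)=O)[C@H](CC=C(C)C)OC(=O)/C(C)=C/C | intermediate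
29 | CNP0407453.3, (1S,3S,4R,5S,6S)‑3‑acetoxy‑4‑[(3S)‑4‑[(2R)‑3,3‑dimethyloxiran‑2‑yl]‑3‑{[(2E)‑2‑methylbut‑2‑enoyl]oxy}but‑1‑en‑2‑yl]‑1‑methyl‑2‑oxo‑7‑oxabicyclo[4.1.0]heptan‑5‑yl (2E)‑2‑methylbut‑2‑enoate | C=C([C@@H]1[C@H](OC(=O)/C(C)=C/C)[C@@H]2O[C@]2(C)C(=O)[C@H]1OC(C)=O)[C@H](C[C@H]1OC1(C)C)OC(=O)/C(C)=C/C | target

**Count**

Total steps: 19. Longest linear sequence: 19 steps (1 → 29); compounds 3, 11, 16 and 24 enter as purchased pieces.

**Steps most likely to fail**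

Step 16 (Mitsunobu at C2). The displacement must take place at a secondary carbon flanked by the oxirane and the branched C1 substituent, with the carboxylate entering on the α face that carries both; slow substitution would open the way to elimination or to retention through acyloxyphosphonium species.

Step 14 (enone epoxidation). Facial selectivity may be poor if ring A reacts through its all‑equatorial half‑chair, where axial attack at C3 is syn to O‑2, and the basic peroxide may cleave the α‑acetoxy ketone. The fallback sets the oxirane before the ring expansion and sets out from 19. Hydroxyl‑directed epoxidation with VO(acac)2/t‑BuOOH in CH2Cl2 at 0 °C delivers oxygen syn to the tertiary C5 hydroxyl, that is on the α face and anti to the silyloxy group, to give the epoxy hydroxy aldehyde F1. The same amine‑mediated α‑ketol shift (Et3N, MeOH) then gives the epoxy ketol F2. Acetylation of F2 (Ac2O, pyridine, DMAP) returns to the route at 22.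

Step 12 (α‑ketol shift). Under base the product ketol can enolise towards C6, which scrambles C6 and allows vinylogous loss of the C2 silyloxy group; the shift may also run through a hydrogen‑bonded syn array and deliver the C6 epimer. The fallback uses chelation control and then inversion, and sets out from 19. Al(Ot‑Bu)3 in toluene at 60 °C (non‑basic, no hydride to transfer) bridges O‑5 and the formyl oxygen, so C1 adds to the opposite face of the aldehyde and the 6α‑hydroxy enone F3 should result. Mitsunobu reaction of F3 with acetic acid (PPh3, DIAD, THF) is an SN2 displacement next to the ketone that enters from the unhindered β face; it inverts C6 and returns to the route at 21.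

Further compounds
F1 | step 14 | 3α,4α‑epoxide of 19 (2‑hydroxy‑1‑methyl‑4‑silyloxy‑3‑substituted 6‑oxabicyclo[3.1.0]hexane‑2‑carbaldehyde, oxirane syn to the hydroxyl) | C=C([C@@H]1[C@@H](O[Si](C)(C)C(C)(C)C)[C@@H]2O[C@]2(C)[C@@]1(O)C=O)[C@H](CC=C(C)C)OCc1ccc(OC)cc1
F2 | step 14 | deacetyl 22 (6β‑hydroxy‑3α,4α‑epoxy ketone with 2β‑OTBS) | C=C([C@@H]1[C@@H](O[Si](C)(C)C(C)(C)C)[C@@H]2O[C@]2(C)C(=O)[C@H]1O)[C@H](CC=C(C)C)OCc1ccc(OC)cc1
F3 | step 12 | C6 epimer of 20 (6α‑hydroxy enone) | C=C([C@@H]1[C@@H](O[Si](C)(C)C(C)(C)C)C=C(C)C(=O)[C@@H]1O)[C@H](CC=C(C)C)OCc1ccc(OC)cc1
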